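The easy step was to turn the X readings from percent into a concentration. From 20.0 min to 120 min the X readings of this flask scattered without drift, and their mean, taken on the E charged, gave 0.186 M. I called this the X level under crystals, the concentration of X that stands while L is present.

- north-east: E 2 M; Z 2.6 M; G 400 mM; the very flask that is asked about, followed so far
- flask: E 2.0 M; Z 2.60 M; G 400 mM; time 10 h

- north-east (time / min: Q / %, X / %, E / %): 6.00: 71.8, 9.8, 20.8; 20.0: 78.7, 11.3, 12.4; 30.0: 79.5, 10.2, 10.4; 50.0: 78.7, 7.1, 11.5; 80.0: 78.8, 9.5, 12.4; 90.0: 79.8, 7.1, 12.0; 120: 80.5, 10.5, 12.4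

(each reading ± 1 percentage point)

- Q is meant together with its L
- solid, in amounts per volume of the solution: L
- the numbers in the tables scatter with a standard deviation of 1 percentage point
- steps under discussion: E + Z <-> Q; E + Z <-> X; Q + G <-> X + G; L <-> Q

1. share of Q in Q plus X at 5.0 s
2. share of Q in Q plus X at 10 h
3. which of Q and X there is more of at 10 h

I supposed that L stood in this flask, so that dissolved Q sat at a ceiling, and that the step through G held X in a steady ratio to dissolved Q. That is thermodynamic control, and on this supposition the level does not follow the E charged. Taking Q plus X as what the mean E reading leaves, I reckoned a share of 89.5 % at 10 h.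

The neighbouring flask looks nearly the same, with 1.2 M of E instead of 2.0 M and Z unchanged. I expected it to hold the same concentration of X, which on its smaller charge reads 15.5 %, more than the 9.30 % of this flask. So I expected its share of Q to end lower.

The forecast gave 86 % at 5.0 s, 89.5 % at 10 h and Q in the lead, judging that “the flask looks fully equilibrated”.

The flask gave 88.3 % at 5.0 s and 89.7 % at 10 h, with Q ahead at 79.5 % against 9.12 % for X. The share at 5.0 s in this flask stood below full mainly because of the direct loss of E + Z to X: the run without that step gave 98.0 %.

    E + Z ⇌ Q (K = 2.50 M⁻¹, k = 0.00370 M⁻¹ s⁻¹)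
    E + Z ⇌ X (K = 0.970 M⁻¹, k = 4.30 × 10⁻⁴ M⁻¹ s⁻¹)
    Q + G ⇌ X + G, rate k3*[G]*[Q] forward; the back reaction follows from the equilibrium constant (k = 0.0210 M⁻¹ s⁻¹)
    L ⇌ Q, rate k4*(cs4 - [Q]) while solid is left; crystals form when [Q] > cs4 (solubility = 0.470 M, k = 0.700 s⁻¹)

The ceiling on dissolved Q is part of the reason for this flask's high share at 10 h: in the run without that ceiling the share fell from 89.7 % to 72.0 %. With 56.0 % of the E charged lying as L, this flask held X at 0.182 M, beside my level of 0.186 M. The neighbour with 1.2 M of E still held 35.4 % as L and X at 0.182 M, which on its smaller charge is 15.2 % against my 15.5 %, and its share ended at 83.1 %.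

The data were generated by integration on assumed constants, and the scatter is random.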